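| flask | left-handed substrate | right-handed substrate | reagent | free catalyst | racemization catalyst | remark | time |
|---|---|---|---|---|---|---|---|
| ochre | 0.25 M | 0.25 M | 0.88 M | 12 mM | 2.5 mM | run made earlier |  |
| blue | 0.25 M | 0.25 M | 1.4 M | 12 mM | 2.5 mM | run made earlier |  |
| flask | 0.25 M | 0.25 M | 0.625 M | 12 mM | 2.5 mM |  | 40 h |

| run | time / h | left-handed product / % | right-handed product / % | left-handed substrate / % |
|---|---|---|---|---|
| ochre | 5.00 | 34 | 22 | 15 |
| ochre | 10.0 | 43 | 34 | 8 |
| ochre | 15.0 | 49 | 37 | 1 |
| ochre | 20.0 | 49 | 40 | 1 |
| ochre | 25.0 | 50 | 44 | 1 |
| ochre | 30.0 | 50 | 45 | 1 |
| blue | 5.00 | 42 | 31 | 5 |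
| blue | 10.0 | 47 | 40 | 1 |
| blue | 15.0 | 50 | 46 | 1 |
| blue | 20.0 | 49 | 46 | 3 |
| blue | 25.0 | 50 | 51 | 2 |
| blue | 30.0 | 49 | 49 | 0 |

(standard deviation of a reading: 2 percentage points)

- free catalyst is single-handed; left-handed substrate and right-handed substrate are mirror images of each other, charged as a racemate, each of them at the stated concentration
- an excess is the difference of the two amounts in percent of their sum
- an excess is below zero if the other one leads

* left-handed product and right-handed product together, in percent of the left-handed substrate and right-handed substrate charged together, at 40 h
* excess of left-handed product over right-handed product in the product at 40 h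
* whether the exchange between left-handed substrate and right-handed substrate keeps pace with the reaction: how far the product's excess at 40 h gets from its value without exchange to its value with instant exchange (above 80% keeps pace, below 20% hardly takes part, else lags behind)

A ratio orders this dispute. Read from the products, it gives 1.97 in ochre at 5.00 h and 1.89 in blue at 5.00 h, so I take 1.93, a reading with scatter. This is the selectivity factor, the logarithm of the fraction of left-handed substrate left over that of right-handed substrate left, when no exchange runs.

Two chemists argue over the flask. The first says the racemization catalyst keeps the substrates exchanged, so the product's excess holds at (s − 1)/(s + 1), which is 31.7%, and the flask has less reagent than ochre, so exchange has longer to act. The second answers that ochre's excess at 30.0 h reads 5.26%, far less than that, so the substrates react separately and the excess fades.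

I reckon the second view. Ochre's right-handed product at 5.00 h gives a rate constant of 0.157 M⁻¹ h⁻¹ on the mean reagent. In a first round, I hold the reagent for 40 h at its surplus over both substrates, 125 mM. That leaves 45.7% of the right-handed substrate and 22.0% of the left-handed. That round's leftovers put the reagent at 294 mM, and going round again with this as the mean leaves 15.8% and 2.84%. My answer is 90.7% product with an excess of 7.15%.

The forecast also takes the second side, since “this is plain kinetic resolution”. It gives 89% (84% to 93%), an excess of 10% (6% to 14%), and "hardly takes part", a higher excess than mine.

The flask gives 90.2% with an excess of 7.16%, and the exchange hardly takes part, getting 1.9% of the way.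

    left-handed substrate + racemization catalyst ⇌ right-handed substrate + racemization catalyst, rate k1*[racemization catalyst]*[left-handed substrate] forward; the back reaction follows from the equilibrium constant (k = 34.0 M⁻¹ h⁻¹)
    2 racemization catalyst → spent catalyst (k = 2300 M⁻¹ h⁻¹)
    reagent + free catalyst + right-handed substrate → free catalyst + right-handed product (k = 14.0 M⁻² h⁻¹)
    racemization catalyst ⇌ dormant form (K = 12.0, k = 0.650 h⁻¹)
    reagent + free catalyst + left-handed substrate → free catalyst + left-handed product (k = 25.0 M⁻² h⁻¹)

The flask's remainders, 4.0% and 16% of their own charges, give a ratio of 1.74. Now take the neighbour charged with 0.16 M of reagent. That charge allows 32.0% product. If the product splits by s, 78.2% of the right-handed substrate stays, and s then leaves 62.1% of the left-handed, an excess of 26.8%. That neighbour gives 31.0% product with an excess of 23.6%, nearer the first chemist's 31.7% than the flask's 7.16%.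

The runs are simulated for substances that don't exist, noise included.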